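The runs were computed for an exercise; the scatter is artificial.

Start from the reagent.

common to all: free catalyst 1.2 mM

| charge | substrate | reagent | remark | time |
|---|---|---|---|---|
| Wednesday's | 2 M | 1 M | run made earlier |  |
| Tuesday's | 2 M | 1.5 M | run made earlier |  |
| flask | 2.0 M | 2.00 M |  | 30 min |

| run | time / min | product / % | substrate / % |
|---|---|---|---|
| Wednesday's | 1.33 | 1.9 | 96.0 |
| Wednesday's | 3.00 | 4.9 | 92.8 |
| Wednesday's | 8.00 | 12.6 | 82.5 |
| Wednesday's | 20.0 | 24.3 | 66.2 |
| Tuesday's | 2.50 | 4.1 | 91.9 |
| Tuesday's | 6.00 | 10.8 | 84.0 |
| Tuesday's | 12.0 | 19.2 | 72.8 |
| Tuesday's | 20.0 | 26.5 | 62.9 |

(scatter of a reading: 0.5 percentage points)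

* which holds at 30 min: what has brought the reaction to rest, or that it has not come to rest (forward and back rates have come level / all of the substrate has reacted / the reagent has run out first / it is still moving / no working catalyst is left)
* how much product there is at 30 min, in percent of the substrate charged

- a reading or a percentage of product counts all its forms, free or not
- the reaction counts as stopped when no species that holds the substrate changes by six tenths of a point or more over the second half of the time
- a reading of substrate is of its free form alone

I read the runs as a ladder, fastest rung first. At the first reading of Wednesday's run, 1.33 min, substrate and product fall short of the charge by 42.0 mM, far more than the 1.2 mM of catalyst, so in that run substrate already sits in some other form. On the next rung, Tuesday's rate of making product falls from 0.0360 M/min over its first 6.00 min to 0.0183 M/min over its last stretch, about half. The last rung is the reagent: if one reagent goes per product, even the early rate needs 55.6 min to use up the 2.00 M in the new flask, longer than 30 min, so I do not expect the reagent to run out in that flask by then. This says nothing of equilibrium or of the catalyst, but Tuesday's run still gains 7.3 percentage points of product over its last 8.00 min, and on that reading I expect the new flask to be still moving at 30 min.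

Raising the reagent from 1 M to 1.5 M adds just 2.2 points of product at 20.0 min, against a scatter of 0.5 points. From this I carry 0.214, the apparent reagent order: the logarithm of the ratio of product at one time in two runs, divided by the logarithm of the ratio of their reagent charges, other charges equal. It is a rough reading. Scaled by it, Tuesday's reading gives 28.2% at 20.0 min for c(reagent) of 2.00 M, and I commit to nothing further.

The forecast says it is still moving and 34.5%, between 31% and 38%, on its own slightly higher start: “At 2 M reagent I expect about 28.5% at 20 min, plus about 6% more.”

The flask gives 34.7% of product and it is still moving, with 65% of its reagent still there. A flask like Wednesday's, taken to 30 min, holds 30.4%; scaled by the order to c(reagent) of 2.00 M, that becomes 35.3%.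

    substrate + free catalyst → catalyst intermediate A (k = 68.0 /M/min)
    reagent + catalyst intermediate A → catalyst intermediate B (k = 74.0 /M/min)
    catalyst intermediate B ⇌ by-product + catalyst intermediate C (K = 0.340 M, k = 170 /min)
    catalyst intermediate C ⇌ free catalyst + product (K = 0.400 M, k = 190 /min)
    substrate + product ⇌ idle adduct, settled at all times (K = 0.530 /M)
    catalyst intermediate B → spent catalyst (k = 0.0110 /min)

For the neighbour flask, the same charges read at 20 min, the order gave 28.2%; the computed value is 27.9%.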